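Everything rests on cutting ring A at C2=C3, its only bond that touches neither the methyl-bearing quaternary C1 nor the isopropyl carbinol C4. Because C2 and C4 then stand in a 1,4-relationship across the C1–C5 ring fusion, a formyl group on C1 and an acetyl group on C5 of a fully oxygenated cycloheptane (ring B) are joined in one base-mediated aldol condensation, which closes ring A as the trans-fused cyclopentenone with its carbonyl at C4, ready to receive isopropyl. The precursor is the ring-B keto aldehyde with a C6 benzyl ether and two acetonides (C9/C10 diol; C8 carbinol with its CH2O arm), built from a meso furan (4+3) cycloadduct.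

Key step: step 13

Locants: target numbering throughout (ring A = C1–C5; ring B = C1, C5–C10; C14 = the CH2 on C8). β = face of the C1 methyl, α = the opposite face. Target: 1β-Me, 5α-H, 4β-OH, 6α-acyloxy, 8α-O (epoxide), 9α,10α-diol.

Design remarks: C8 carries its oxygen and C14 from the cycloadduct, so the epoxide is closed by displacement and no ketal has to be removed beside an acetonide. C6 is carried as the 6β-benzyl ether that step 8 delivers and is turned into 6α in steps 16 and 17.

Assumption: the (R,R)-amide of step 5 is taken to remove the hydrogen on the future C5; if the sense is the reverse, the (S,S)-amide is used.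

Step 1
Reactants: 1 2,5-bis(hydroxymethyl)furan
Product: 2 2,5-bis(tert-butyldimethylsilyloxymethyl)furan
Conditions: TBSCl, imidazole, DMF, 0 °C to rt
Reagents that add atoms: tert-butyldimethylsilyl chloride, CC(C)(C)[Si](C)(C)Cl
Why: Imidazole-promoted silylation of two unhindered primary alcohols is routine and the silyl ethers tolerate every step up to their planned removal in step 10; no stereocentre is involved.

Step 2
Reactants: 2 2,5-bis(tert-butyldimethylsilyloxymethyl)furan; 3 1,1,3-trichloroacetone
Product: 5 meso-1,5-bis(tert-butyldimethylsilyloxymethyl)-8-oxabicyclo[3.2.1]oct-6-en-3-one, via dichloro cycloadduct 4 (not isolated)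
Conditions: 3, Et3N, CF3CH2OH, 0 °C to rt; then Zn–Cu, NH4Cl, MeOH, rt
Reagents that add atoms: 1,1,3-trichloroacetone, ClCC(=O)C(Cl)Cl
Why: Oxyallyl cation (4+3) cycloaddition: amine-induced loss of HCl from 3 in the ionising solvent gives a dichloro-oxyallyl cation that adds across C2/C5 of the electron-rich furan, and Zn–Cu reductive dechlorination converges all chloro epimers of 4 on one meso ketone in which the bridge forces the two bridgehead C–O bonds cis.

Step 3
Reactants: 5 meso-1,5-bis(tert-butyldimethylsilyloxymethyl)-8-oxabicyclo[3.2.1]oct-6-en-3-one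
Product: 6 meso exo,exo-6,7-diol of 5 (both hydroxyls cis to the oxygen bridge; future 9α,10α-diol)
Conditions: OsO4 (2 mol %), NMO, acetone/H2O, rt
Reagents that add atoms: N-methylmorpholine N-oxide, C[N+]1([O-])CCOCC1; water, O
Why: Upjohn dihydroxylation: OsO4 adds suprafacially to the strained alkene from the exo face (the side of the oxygen bridge, away from the three-carbon ketone bridge), so both hydroxyls end up cis to the bridge oxygen, which fixes the future C9 and C10 relative to C8.

Step 4
Reactants: 6 meso exo,exo-6,7-diol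
Product: 7 meso 6,7-O-isopropylidene derivative of 6
Conditions: Me2C(OMe)2, PPTS (cat.), acetone, rt
Reagents that add atoms: 2,2-dimethoxypropane, COC(C)(C)OC
Why: Acid-catalysed acetonide formation (transketalisation) on the cis-1,2-diol, under conditions that primary silyl ethers tolerate.

Step 5
Reactants: 7 meso acetonide ketone
Product: 8 3-trimethylsilyloxy-2-ene derived from 7 (enol double bond between the future C5 and C6; single enantiomer)
Conditions: (R,R)-bis(1-phenylethyl)amine·HCl, n-BuLi (2 equiv), THF, −78 to 0 °C; then TMSCl, 7, −100 °C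
Reagents that add atoms: chlorotrimethylsilane, C[Si](C)(C)Cl
Why: Enantioselective deprotonation of a meso 8-oxabicyclo[3.2.1]octan-3-one by a chiral lithium amide with in situ silylation: the base distinguishes the two enantiotopic axial α-hydrogens, and enolisation toward the future C5 is the event that sets the absolute configuration of every later compound.

Step 6
Reactants: 8 trimethylsilyl enol ether
Product: 9 cycloheptenone (C6 ketone; C1=C5; 1-CH2OTBS; 8α-OTMS; 8β-CH2OTBS; 9α,10α-O-isopropylidene)
Conditions: TMSOTf (10 mol %), CH2Cl2, −78 to −40 °C; Et3N quench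
Reagents that add atoms: none
Why: Lewis-acid-induced β-elimination (opening of the oxygen bridge): silyl triflate activates the bridge oxygen, the enol ether expels the allylic C1–O bond, the only one it can reach, and the silyl group ends on the new tertiary C8 alkoxide, relief of bicyclic strain driving the isomerisation while C8, C9 and C10 are untouched.

Step 7
Reactants: 9 cycloheptenone; 10 methyllithium (as Me2CuLi); 11 acetaldehyde
Product: 12 β-hydroxy ketone (1β-methyl; 1α-CH2OTBS; 5α-H; 5β-[(1R)-1-hydroxyethyl]; C6 ketone; C8 to C10 as in 9)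
Conditions: MeLi (10), CuI, Et2O, 0 °C; 9, −78 to −20 °C; then CH3CHO (11), −78 °C; aq NH4Cl
Reagents that add atoms: lithium dimethylcuprate Me2CuLi (from 10 and CuI), [Li+].C[Cu-]C; acetaldehyde, CC=O
Why: Cuprate conjugate addition followed by aldol trapping: Me2CuLi adds to C1 anti to the γ-oxygen at C10 and to the α-face acetonide (C1 methyl β), the enolate then takes up acetaldehyde at C5 from the β face, away from the bulkier 1α-CH2OTBS group, and the chair transition state of the ring (E)-enolate favours the anti aldol drawn, whose C4 centre is erased in step 12.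

Step 8
Reactants: 12 β-hydroxy ketone; 11 acetaldehyde
Product: 13 1,3-anti diol monoacetate (6β-OH; C4 acetate; otherwise as 12)
Conditions: SmI2 (30 mol %), CH3CHO (8 equiv), THF, −10 °C
Reagents that add atoms: acetaldehyde, CC=O
Why: Evans–Tishchenko reduction: the samarium-bound hemiacetal formed from the C4 hydroxyl and acetaldehyde transfers hydride to C6 through a chair transition state, giving the 1,3-anti product (6β-OH from the anti aldol) and leaving the two oxygens differentiated as acetate and free alcohol; C6 is reset in steps 16 and 17.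

Step 9
Reactants: 13 diol monoacetate
Product: 14 6β-benzyl ether of 13
Conditions: BnOC(=NH)CCl3, TfOH (5 mol %), CH2Cl2/cyclohexane, 0 °C
Reagents that add atoms: benzyl 2,2,2-trichloroacetimidate, N=C(OCc1ccccc1)C(Cl)(Cl)Cl
Why: Acid-catalysed benzylation with the trichloroacetimidate avoids the base that would make the acetate migrate, and catalytic triflic acid at 0 °C is tolerated by acetonide and silyl ethers; no stereocentre changes.

Step 10
Reactants: 14 benzyl ether
Product: 16 tetraol (C2-OH; C4-OH; C8-OH; C14-OH free; 6β-OBn; 9α,10α-acetonide), via triol acetate 15 (not isolated)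
Conditions: TBAF, THF, rt; then K2CO3, MeOH, rt
Reagents that add atoms: none
Why: Fluoride desilylation removes the three silyl ethers and carbonate-catalysed transesterification then removes the acetate, conditions to which benzyl ether and acetonide are inert.

Step 11
Reactants: 16 tetraol
Product: 17 bis-acetonide diol (8α-O/C14-O acetonide; 9α,10α-acetonide; C2-OH and C4-OH free; 6β-OBn)
Conditions: Me2C(OMe)2, PPTS (cat.), acetone, rt
Reagents that add atoms: 2,2-dimethoxypropane, COC(C)(C)OC
Why: Acetonide formation is selective by ring size: among the four hydroxyls only C8-OH/C14-OH form a 1,2-diol, so a five-membered ketal closes there and the 1,4-related C2 and C4 hydroxyls stay free.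

Step 12
Reactants: 17 bis-acetonide diol
Product: 18 keto aldehyde (1α-CHO; 1β-Me; 5β-acetyl; 5α-H; 6β-OBn; both acetonides)
Conditions: (COCl)2, DMSO, CH2Cl2, −78 °C; Et3N, −78 to −20 °C
Reagents that add atoms: none
Why: Swern oxidation activates both hydroxyls at −78 °C before any carbonyl exists, so the 1,4-diol gives the keto aldehyde without lactol or lactone formation, and the cold amine treatment should not epimerise C5.

Step 13
Reactants: 18 keto aldehyde
Product: 20 trans-fused cyclopentenone (C4 ketone; C2=C3; 1β-Me; 5α-H; 6β-OBn; both acetonides), via ring-A aldol 19 (not isolated)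
Conditions: KOH (0.5 M), MeOH, 0 °C to rt
Reagents that add atoms: none
Why: The base reversibly enolises the acetyl methyl group (C3), the C3 enolate adds to the C2 formyl carbon, and the β-hydroxy ketone 19 loses water by E1cB to give the C2=C3 enone conjugated to the C4 carbonyl. This is the classical base-mediated intramolecular aldol condensation of a 1,4-dicarbonyl compound to a cyclopentenone. Ring A closes in the 5-(enolendo)-exo-trig mode, the only five-membered closure open to a 1,4-keto aldehyde and routine for this compound class. No stereocentre is created: C1 and C5 are carried over from 18 and the C2 carbinol of 19 disappears on dehydration. The step needs site selectivity for the C3 enolate and retention of the trans C1/C5 relationship: the formyl group on quaternary C1 cannot enolise, a C5 enolate could reach it only through a three-membered ring, and the hindered C5 methine is deprotonated more slowly than the methyl group, so dilute base at low temperature is used to finish the condensation before C5 epimerises or benzyl oxide is lost from C6.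

Step 14
Reactants: 20 cyclopentenone; 21 isopropylmagnesium chloride
Product: 22 tertiary allylic alcohol (4β-OH; 4α-isopropyl; C2=C3 retained)
Conditions: i-PrMgCl, CeCl3, THF, −78 to 0 °C; aq NH4Cl
Reagents that add atoms: isopropylmagnesium chloride, CC(C)[Mg]Cl
Why: Organocerium 1,2-addition (low basicity, high oxophilicity) to the enolisable cyclopentenone: the reagent reaches C4 from the α face, opposite the angular C1 methyl and the 6β-benzyloxy group, which gives the 4β-hydroxy-4α-isopropyl carbinol.

Step 15
Reactants: 22 tertiary allylic alcohol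
Product: 23 saturated 4β,6β-diol (ring A saturated; benzyl removed)
Conditions: H2 (1 atm), 10% Pd/C, EtOAc, rt
Reagents that add atoms: none
Why: Heterogeneous catalytic hydrogenation saturates the cis-disubstituted C2=C3 bond and hydrogenolyses the benzyl ether in one operation; no stereocentre is formed and acetonides and the tertiary alcohol are inert.

Step 16
Reactants: 23 4β,6β-diol
Product: 24 4β-hydroxy 6-ketone
Conditions: Dess–Martin periodinane, CH2Cl2, 0 °C to rt
Reagents that add atoms: none
Why: Dess–Martin oxidation converts the only secondary alcohol into the ketone under non-basic conditions, so C5 is not epimerised and the β-hydroxy ketone is not cleaved by retro-aldol reaction.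

Step 17
Reactants: 24 4β-hydroxy 6-ketone
Product: 25 4β,6α-diol
Conditions: Me4NBH(OAc)3, MeCN/AcOH (1:1), −20 °C
Reagents that add atoms: none
Why: Saksena–Evans hydroxyl-directed reduction: the 4β-hydroxyl exchanges onto boron and delivers hydride intramolecularly to the β face of C6, the only face the trans-fused skeleton lets the C4–O–B–H arm reach, so the 6α-alcohol is formed, and a ketone without such a neighbour is not reduced by this reagent.

Step 18
Reactants: 25 4β,6α-diol; 26 3-methylbutanoic anhydride
Product: 27 6α-(3-methylbutanoate) of 25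
Conditions: (Me2CHCH2CO)2O, DMAP, Et3N, CH2Cl2, rt
Reagents that add atoms: 3-methylbutanoic anhydride, CC(C)CC(=O)OC(=O)CC(C)C
Why: DMAP-catalysed acylation esterifies the secondary C6 alcohol, while the hindered tertiary C4 hydroxyl does not react at room temperature.

Step 19
Reactants: 27 ester bis-acetonide
Product: 28 pentahydroxy ester (4β-OH; 8α-OH; C14-OH; 9α,10α-diol; 6α-ester)
Conditions: AcOH/H2O (4:1), 50 °C
Reagents that add atoms: none
Why: Acid-catalysed acetal hydrolysis frees both diols; the ester and the tertiary alcohols tolerate warm dilute acetic acid.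

Step 20
Reactants: 28 pentahydroxy ester
Product: 30 target CNP0307265.1 (8α-O spiro-epoxide; 9α,10α-diol; 4β-OH; 6α-ester), via C14 tosylate 29 (not isolated)
Conditions: TsCl, Et3N, DMAP (cat.), CH2Cl2, −10 °C; then DBU, rt
Reagents that add atoms: none
Why: Selective sulfonylation of the single primary hydroxyl followed by intramolecular Williamson displacement (3-exo-tet) by the neighbouring tertiary C8 alkoxide closes the spiro-epoxide with retention at C8, so the epoxide oxygen stays α as set in step 3, and the cis C9 hydroxyl cannot open it because it cannot attack C8 from the rear.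

Compound list
1 | 2,5-bis(hydroxymethyl)furan | OCc1ccc(CO)o1 | starting material
2 | 2,5-bis(tert-butyldimethylsilyloxymethyl)furan | CC(C)(C)[Si](C)(C)OCc1ccc(CO[Si](C)(C)C(C)(C)C)o1 | intermediate
3 | 1,1,3-trichloroacetone | ClCC(=O)C(Cl)Cl | starting material
4 | 2,4-dichloro-1,5-bis(tert-butyldimethylsilyloxymethyl)-8-oxabicyclo[3.2.1]oct-6-en-3-one (chlorine epimers, centres left open) | O=C1C(Cl)[C@]2(CO[Si](C)(C)C(C)(C)C)C=C[C@](CO[Si](C)(C)C(C)(C)C)(C1Cl)O2 | intermediate
5 | meso-1,5-bis(tert-butyldimethylsilyloxymethyl)-8-oxabicyclo[3.2.1]oct-6-en-3-one | O=C1C[C@]2(CO[Si](C)(C)C(C)(C)C)C=C[C@](CO[Si](C)(C)C(C)(C)C)(C1)O2 | intermediate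
6 | meso exo,exo-6,7-dihydroxy derivative of 5 (saturated C6–C7) | O=C1C[C@]2(CO[Si](C)(C)C(C)(C)C)[C@@H](O)[C@@H](O)[C@](CO[Si](C)(C)C(C)(C)C)(C1)O2 | intermediate
7 | meso exo,exo-6,7-O-isopropylidene ketone | O=C1C[C@]2(CO[Si](C)(C)C(C)(C)C)[C@@H](OC(C)(C)O3)[C@@H]3[C@](CO[Si](C)(C)C(C)(C)C)(C1)O2 | intermediate
8 | trimethylsilyl enol ether of 7, enol double bond toward the future C5 | C[Si](C)(C)OC=1C[C@]2(CO[Si](C)(C)C(C)(C)C)[C@@H](OC(C)(C)O3)[C@@H]3[C@](CO[Si](C)(C)C(C)(C)C)(C=1)O2 | intermediate
9 | cycloheptenone: C6 ketone, C1=C5, 1-CH2OTBS, 8α-OTMS, 8β-CH2OTBS, 9α,10α-O-isopropylidene | O=C1C[C@](O[Si](C)(C)C)(CO[Si](C)(C)C(C)(C)C)[C@@H](OC(C)(C)O2)[C@@H]2C(CO[Si](C)(C)C(C)(C)C)=C1 | intermediate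
10 | methyllithium | [Li]C | starting material
11 | acetaldehyde | CC=O | starting material
12 | β-hydroxy ketone: 1β-Me, 1α-CH2OTBS, 5α-H, 5β-[(1R)-1-hydroxyethyl], C6 ketone | O=C1C[C@](O[Si](C)(C)C)(CO[Si](C)(C)C(C)(C)C)[C@@H](OC(C)(C)O2)[C@@H]2[C@@](C)(CO[Si](C)(C)C(C)(C)C)[C@@H]1[C@@H](C)O | intermediate
13 | 1,3-anti diol monoacetate: 6β-OH, C4 acetate | O[C@@H]1C[C@](O[Si](C)(C)C)(CO[Si](C)(C)C(C)(C)C)[C@@H](OC(C)(C)O2)[C@@H]2[C@@](C)(CO[Si](C)(C)C(C)(C)C)[C@@H]1[C@@H](C)OC(C)=O | intermediate
14 | 6β-benzyl ether of 13 | c1ccccc1CO[C@@H]2C[C@](O[Si](C)(C)C)(CO[Si](C)(C)C(C)(C)C)[C@@H](OC(C)(C)O3)[C@@H]3[C@@](C)(CO[Si](C)(C)C(C)(C)C)[C@@H]2[C@@H](C)OC(C)=O | intermediate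
15 | triol acetate: C2-OH, C8-OH, C14-OH free, C4 acetate | c1ccccc1CO[C@@H]2C[C@](O)(CO)[C@@H](OC(C)(C)O3)[C@@H]3[C@@](C)(CO)[C@@H]2[C@@H](C)OC(C)=O | intermediate
16 | tetraol: C2-OH, C4-OH, C8-OH, C14-OH free; 6β-OBn; 9α,10α-acetonide | c1ccccc1CO[C@@H]2C[C@](O)(CO)[C@@H](OC(C)(C)O3)[C@@H]3[C@@](C)(CO)[C@@H]2[C@@H](C)O | intermediate
17 | bis-acetonide diol: C2-OH and C4-OH free | c1ccccc1CO[C@@H]2C[C@]3(COC(C)(C)O3)[C@@H](OC(C)(C)O4)[C@@H]4[C@@](C)(CO)[C@@H]2[C@@H](C)O | intermediate
18 | keto aldehyde: 1α-CHO, 1β-Me, 5β-acetyl, 6β-OBn, two acetonides | c1ccccc1CO[C@@H]2C[C@]3(COC(C)(C)O3)[C@@H](OC(C)(C)O4)[C@@H]4[C@@](C)(C=O)[C@@H]2C(C)=O | intermediate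
19 | ring-A aldol: 2-hydroxy 4-ketone (C2 centre left open) | c1ccccc1CO[C@@H]2C[C@]3(COC(C)(C)O3)[C@@H](OC(C)(C)O4)[C@@H]4[C@@]5(C)C(O)CC(=O)[C@H]25 | intermediate
20 | trans-fused cyclopentenone: C4 ketone, C2=C3 | c1ccccc1CO[C@@H]2C[C@]3(COC(C)(C)O3)[C@@H](OC(C)(C)O4)[C@@H]4[C@@]5(C)C=CC(=O)[C@H]25 | intermediate
21 | isopropylmagnesium chloride | CC(C)[Mg]Cl | starting material
22 | tertiary allylic alcohol: 4β-OH, 4α-isopropyl, C2=C3 | c1ccccc1CO[C@@H]2C[C@]3(COC(C)(C)O3)[C@@H](OC(C)(C)O4)[C@@H]4[C@@]5(C)C=C[C@@](O)(C(C)C)[C@H]25 | intermediate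
23 | saturated 4β,6β-diol bis-acetonide | O[C@@H]1C[C@]2(COC(C)(C)O2)[C@@H](OC(C)(C)O3)[C@@H]3[C@@]4(C)CC[C@@](O)(C(C)C)[C@H]14 | intermediate
24 | 4β-hydroxy 6-ketone bis-acetonide | O=C1C[C@]2(COC(C)(C)O2)[C@@H](OC(C)(C)O3)[C@@H]3[C@@]4(C)CC[C@@](O)(C(C)C)[C@H]14 | intermediate
25 | 4β,6α-diol bis-acetonide | O[C@H]1C[C@]2(COC(C)(C)O2)[C@@H](OC(C)(C)O3)[C@@H]3[C@@]4(C)CC[C@@](O)(C(C)C)[C@H]14 | intermediate
26 | 3-methylbutanoic anhydride | CC(C)CC(=O)OC(=O)CC(C)C | starting material
27 | 6α-(3-methylbutanoate) bis-acetonide | CC(C)CC(=O)O[C@H]1C[C@]2(COC(C)(C)O2)[C@@H](OC(C)(C)O3)[C@@H]3[C@@]4(C)CC[C@@](O)(C(C)C)[C@H]14 | intermediate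
28 | pentahydroxy ester: 4β, 8α, 9α, 10α and C14 hydroxyls free | CC(C)CC(=O)O[C@H]1C[C@](O)(CO)[C@@H](O)[C@@H](O)[C@@]2(C)CC[C@@](O)(C(C)C)[C@H]12 | intermediate
29 | C14 p-toluenesulfonate of 28 | CC(C)CC(=O)O[C@H]1C[C@](O)(COS(=O)(=O)c2ccc(C)cc2)[C@@H](O)[C@@H](O)[C@@]3(C)CC[C@@](O)(C(C)C)[C@H]13 | intermediate
30 | CNP0307265.1 | CC(C)CC(=O)O[C@H]1C[C@]2(CO2)[C@@H](O)[C@@H](O)[C@@]2(C)CC[C@@](O)(C(C)C)[C@H]12 | target

Total steps: 20. Longest linear sequence: 20 steps (1 to 30; the route is fully linear).

Steps most likely to fail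

Risk A, step 13. Under the equilibrating base, deprotonation at C5 may compete with the wanted methyl enolisation. That would epimerise the ring fusion or expel benzyl oxide from C6, before or after ring closure. The fallback sets out from 18 and returns at 20. Soft enolisation with TMSOTf/Et3N at −78 °C converts the acetyl group into its terminal trimethylsilyl enol ether F1; the hindered C5 methine should not be touched. BF3·OEt2 at −78 °C then closes ring A by an intramolecular Mukaiyama aldol addition onto the C2 aldehyde and gives aldol 19, now isolated. The Burgess reagent dehydrates 19 by syn elimination under neutral conditions to 20. C–C bond formation and dehydration are thus separated and C5 never meets a base stronger than a tertiary amine.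

Risk B, step 7. Conjugate addition at the fully substituted β-carbon may be slow, letting 1,2-addition or enolisation compete. The aldol trapping may also be reversible or incompletely face-selective at C5. The fallback sets out from 9 and returns at 12. Me2CuLi in the presence of TMSCl (silyl-accelerated conjugate addition) gives the trimethylsilyl enol ether F2, which is isolated. A Mukaiyama aldol addition with acetaldehyde and BF3·OEt2 at −78 °C then installs the side chain through an open transition state and gives 12 after aqueous work-up.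

Risk C, step 5. The chiral base may discriminate poorly between the two enantiotopic α-methylene groups, which are flanked here by substituted bridgeheads, so that the enantiomeric purity of the whole series would be too low. The fallback sets out from 7 and returns at 9. Deprotonation with achiral LDA/TMSCl gives 8 together with its mirror image, the ent-enol ether F3. The conditions of step 6 convert the pair into 9 and the ent-enone F4. The racemate is resolved by preparative chromatography on a chiral stationary phase and 9 goes on.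

Further compounds
F1 | step 13 | terminal trimethylsilyl enol ether of the acetyl group of 18 | c1ccccc1CO[C@@H]2C[C@]3(COC(C)(C)O3)[C@@H](OC(C)(C)O4)[C@@H]4[C@@](C)(C=O)[C@@H]2C(=C)O[Si](C)(C)C
F2 | step 7 | C5=C6 trimethylsilyl enol ether from conjugate addition to 9 (1β-Me, 1α-CH2OTBS) | C[Si](C)(C)OC=1C[C@](O[Si](C)(C)C)(CO[Si](C)(C)C(C)(C)C)[C@@H](OC(C)(C)O2)[C@@H]2[C@@](C)(CO[Si](C)(C)C(C)(C)C)C=1
F3 | step 5 | ent-enol ether (mirror image of 8) | C[Si](C)(C)OC=1C[C@@]2(CO[Si](C)(C)C(C)(C)C)[C@H](OC(C)(C)O3)[C@H]3[C@@](CO[Si](C)(C)C(C)(C)C)(C=1)O2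
F4 | step 5 | ent-enone (mirror image of 9) | O=C1C[C@@](O[Si](C)(C)C)(CO[Si](C)(C)C(C)(C)C)[C@H](OC(C)(C)O2)[C@H]2C(CO[Si](C)(C)C(C)(C)C)=C1
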